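**Retrosynthetic overview**

1. The ten-membered ring is closed last at C9–C10: an eleven-membered alkenyl(alkyl)borate, formed in the flask from iodo boronate 24, contracts by an iodine-triggered 1,2-shift of C9 from boron to C10 (Zweifel type) and loses boron and iodide to give the exo-methylene carbocycle 28.
2. Butenolide B (C6, C7, C11–C13) comes from propargylic alcohol 18 by hydroxyl-directed anti-carbomagnesiation with vinylmagnesium chloride and CO2; hydroboration then places boron on C9.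
3. The (Z)-C4=C5 enynone 17 comes from opening butenolide A (13) with a propargyl-ether acetylide; 13 is made by the same carbomagnesiation/CO2 sequence with MeMgBr (C15), so the ring fixes the alkene geometry.
4. Stereocentres: C3 by catalytic aldol (4 + 5), C1 by 1,3-anti reduction, C6 by CBS reduction. Ring order: butenolide A (temporary), butenolide B, then the carbocycle.

Assumption: carbons carry germacrane labels (C1–C10 ring, C11–C13 lactone carbons, C14 exocyclic methylene, C15 methyl), and where a chiral catalyst is named its enantiomer is the one that gives the configuration drawn.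

**Route**

Step 1
Reactants: 1 (1-bromoethenyl)trimethylsilane; 2 N-methoxy-N-methylacetamide
Product: 4 3-(trimethylsilyl)but-3-en-2-one, via Grignard reagent 3 (not isolated)
Conditions: Mg, THF, 50 °C; then 2, 0 °C; 1 M HCl
Reagents that add atoms: none
Why: Weinreb ketone synthesis, in which the alkenyl Grignard reagent acylates the amide only once because the chelated tetrahedral adduct survives until work-up.

Step 2
Reactants: 4 3-(trimethylsilyl)but-3-en-2-one; 5 3-(trimethylsilyl)prop-2-ynal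
Product: 6 (5S)-5-hydroxy-2,7-bis(trimethylsilyl)hept-1-en-6-yn-3-one
Conditions: ProPhenol (2,6-bis{[2-(hydroxydiphenylmethyl)pyrrolidin-1-yl]methyl}-4-methylphenol, 10 mol %; the enantiomer that gives the drawn configuration of 6), Et2Zn (20 mol %), 4 Å MS, THF, 0 °C
Reagents that add atoms: none
Why: Direct catalytic asymmetric aldol addition of a methyl vinyl ketone-type donor through a dinuclear zinc enolate, whose ligand pocket fixes the face of the ynal and so sets C3 (S).

Step 3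
Reactants: 6 (5S)-5-hydroxy-2,7-bis(trimethylsilyl)hept-1-en-6-yn-3-one
Product: 7 (3S,5S)-2,7-bis(trimethylsilyl)hept-1-en-6-yne-3,5-diol
Conditions: Me4NBH(OAc)3, MeCN/AcOH 1:1, −30 °C
Reagents that add atoms: none
Why: Evans–Saksena reduction, in which the C3 alkoxy(diacetoxy)borohydride delivers hydride intramolecularly through a chair transition state and gives the 1,3-anti diol, setting C1 (S).

Step 4
Reactants: 7 (3S,5S)-2,7-bis(trimethylsilyl)hept-1-en-6-yne-3,5-diol
Product: 8 (3S,5S)-2-(trimethylsilyl)hept-1-en-6-yne-3,5-diol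
Conditions: K2CO3 (cat.), MeOH, 0 °C to rt
Reagents that add atoms: none
Why: Methanolysis of the alkynyl C–Si bond, which is far faster than cleavage of the alkenyl C–Si bond, so only the alkyne is freed.

Step 5
Reactants: 8 (3S,5S)-2-(trimethylsilyl)hept-1-en-6-yne-3,5-diol; 9 methylmagnesium bromide; 10 carbon dioxide
Product: 13 (5S)-5-[(2S)-2-hydroxy-3-(trimethylsilyl)but-3-en-1-yl]-4-methylfuran-2(5H)-one (butenolide A), via alkenylmagnesium species 11 (not isolated), via hydroxy acid 12 (not isolated)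
Conditions: MeMgBr (4.5 equiv), CuI (10 mol %), THF, −10 °C to rt; CO2, −20 °C to rt; 1 M HCl
Reagents that add atoms: none
Why: Hydroxyl-directed anti-carbomagnesiation of a propargylic alcohol (Duboudin–Fallis type) puts the methyl on C4 and magnesium on C5 cis to the carbinol, so carboxylation and lactonisation give the butenolide with the C4=C5 geometry locked and C3 untouched.

Step 6
Reactants: 13 butenolide A; 14 tert-butyl(diphenyl)(prop-2-yn-1-yloxy)silane
Product: 17 (5Z,7S,9S)-1-{[tert-butyl(diphenyl)silyl]oxy}-6-methyl-7,9-bis[(triethylsilyl)oxy]-10-(trimethylsilyl)undeca-5,10-dien-2-yn-4-one, via lithium acetylide 15 (not isolated), via dilithium dialkoxide 16 (not isolated)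
Conditions: 14 (2.3 equiv), n-BuLi (2.2 equiv), THF, −78 °C; CeCl3; 13, −78 °C; Et3SiCl (3 equiv), −78 to 0 °C
Reagents that add atoms: chlorotriethylsilane, CC[Si](Cl)(CC)CC
Why: Acetylide addition to the lactone carbonyl (nucleophilic acyl substitution with ring opening) followed by silylation of both alkoxides traps the open (Z)-enynone, whose alkene geometry is inherited from the ring.

Step 7
Reactants: 17 (Z)-enynone
Product: 18 (4R,5Z,7S,9S)-1-{[tert-butyl(diphenyl)silyl]oxy}-6-methyl-7,9-bis[(triethylsilyl)oxy]-10-(trimethylsilyl)undeca-5,10-dien-2-yn-4-ol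
Conditions: (R)-Me-CBS ((R)-1-methyl-3,3-diphenyltetrahydro-1H,3H-pyrrolo[1,2-c][1,3,2]oxazaborole, 20 mol %), catecholborane, toluene, −78 °C
Reagents that add atoms: none
Why: Corey–Bakshi–Shibata reduction, in which the alkynyl group acts as the small substituent and the branched (Z)-alkenyl group as the large one, so the reagent-controlled hydride delivery sets C6 (R).

Step 8
Reactants: 18 propargylic alcohol; 19 ethenylmagnesium chloride; 10 carbon dioxide
Product: 22 (5R)-3-{[tert-butyl(diphenyl)silyl]oxymethyl}-4-ethenyl-5-[(1Z,3S,5S)-2-methyl-3,5-bis[(triethylsilyl)oxy]-6-(trimethylsilyl)hepta-1,6-dien-1-yl]furan-2(5H)-one (butenolide B), via alkenylmagnesium species 20 (not isolated), via hydroxy acid 21 (not isolated)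
Conditions: CH2=CHMgCl (5 equiv), THF, 50 °C; CO2, −20 °C to rt; 0.5 M HCl to pH 3, 0 °C
Reagents that add atoms: none
Why: Hydroxyl-directed anti-carbomagnesiation of the internal alkyne delivers vinyl to C7 and holds magnesium on C11 cis to the C6 alkoxide in a five-membered chelate, so CO2 capture and lactonisation give the tetrasubstituted butenolide without touching C6.

Step 9
Reactants: 22 butenolide B
Product: 23 (5R)-3-{[tert-butyl(diphenyl)silyl]oxymethyl}-5-[(1Z,3S,5S)-2-methyl-3,5-bis[(triethylsilyl)oxy]-6-(trimethylsilyl)hepta-1,6-dien-1-yl]-4-[2-(4,4,5,5-tetramethyl-1,3,2-dioxaborolan-2-yl)ethyl]furan-2(5H)-one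
Conditions: pinacolborane (1.2 equiv), [Ir(cod)Cl]2 (1.5 mol %), bis(diphenylphosphino)methane (3 mol %), CH2Cl2, rt
Reagents that add atoms: pinacolborane, [H]B1OC(C)(C)C(C)(C)O1
Why: Iridium-catalysed anti-Markovnikov hydroboration, selective for the only monosubstituted alkene, places boron on C9 and leaves the hindered trisubstituted, silyl-substituted and butenolide alkenes alone.

Step 10
Reactants: 23 alkyl boronate
Product: 24 (5R)-3-{[tert-butyl(diphenyl)silyl]oxymethyl}-5-[(1Z,3S,5S)-6-iodo-2-methyl-3,5-bis[(triethylsilyl)oxy]hepta-1,6-dien-1-yl]-4-[2-(4,4,5,5-tetramethyl-1,3,2-dioxaborolan-2-yl)ethyl]furan-2(5H)-one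
Conditions: N-iodosuccinimide (1.3 equiv), MeCN, 0 °C, dark
Reagents that add atoms: N-iodosuccinimide, O=C1CCC(=O)N1I
Why: Ipso-iododesilylation of the vinylsilane through a β-silyl-stabilised cation replaces silicon on C10 by iodine with the alkene position retained.

Step 11
Reactants: 24 iodo boronate
Product: 28 (7S,9S,10Z,11aR)-3-{[tert-butyl(diphenyl)silyl]oxymethyl}-10-methyl-6-methylidene-7,9-bis[(triethylsilyl)oxy]-4,5,6,7,8,9-hexahydrocyclodeca[b]furan-2(11aH)-one, via alkenylmagnesium chloride 25 (not isolated), via cyclic borate 26 (not isolated), via iodo boronate 27 (not isolated)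
Conditions: i-PrMgCl·LiCl (1.1 equiv), THF, −40 °C; THF/DMSO 4:1, 0.002 M, 0 °C; I2 (1.2 equiv), MeOH, −78 °C; NaOMe, −78 to 0 °C
Reagents that add atoms: none
Why: Proposed new method: iodine–magnesium exchange gives alkenylmagnesium 25, which closes on the pendant pinacol boronate to the eleven-membered ate complex 26, iodine then attacks the terminal CH2 and triggers a 1,2-shift of C9 from boron to C10 that contracts the ring to the ten-membered carbocycle 27, and methoxide-induced anti elimination of boron and iodide leaves the exo-methylene with no stereocentre formed or touched; the closest known reactions are the intermolecular Zweifel olefination of boronic esters with α-substituted vinyl Grignard reagents and B-alkyl Suzuki macrocyclisation.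

Step 12
Reactants: 28 bis(triethylsilyl) macrocycle; 29 acetic anhydride
Product: 31 (7S,9S,10Z,11aR)-3-{[tert-butyl(diphenyl)silyl]oxymethyl}-10-methyl-6-methylidene-2-oxo-2,4,5,6,7,8,9,11a-octahydrocyclodeca[b]furan-7,9-diyl diacetate, via diol 30 (not isolated)
Conditions: pyridinium p-toluenesulfonate, MeOH/CH2Cl2, 0 °C; evaporate; Ac2O, pyridine, DMAP (cat.), 0 °C to rt
Reagents that add atoms: none
Why: Mild acid methanolysis removes the two secondary triethylsilyl ethers but not the primary tert-butyldiphenylsilyl ether, and the crude diol is acetylated at C1 and C3 with retention.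

Step 13
Reactants: 31 diacetate silyl ether
Product: 32 (7S,9S,10Z,11aR)-3-(hydroxymethyl)-10-methyl-6-methylidene-2-oxo-2,4,5,6,7,8,9,11a-octahydrocyclodeca[b]furan-7,9-diyl diacetate (target)
Conditions: HF·pyridine, pyridine/THF, 0 °C to rt
Reagents that add atoms: none
Why: Fluoride-mediated desilylation frees the primary C13 alcohol under buffered conditions that leave the two allylic acetates and the butenolide intact.

**Compound list**

1 | (1-bromoethenyl)trimethylsilane | C=C(Br)[Si](C)(C)C | starting material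
2 | N-methoxy-N-methylacetamide | CC(=O)N(C)OC | starting material
3 | [1-(trimethylsilyl)ethenyl]magnesium bromide | C=C([Mg]Br)[Si](C)(C)C | intermediate
4 | 3-(trimethylsilyl)but-3-en-2-one | CC(=O)C(=C)[Si](C)(C)C | intermediate
5 | 3-(trimethylsilyl)prop-2-ynal | O=CC#C[Si](C)(C)C | starting material
6 | (5S)-5-hydroxy-2,7-bis(trimethylsilyl)hept-1-en-6-yn-3-one | C=C([Si](C)(C)C)C(=O)C[C@H](O)C#C[Si](C)(C)C | intermediate
7 | (3S,5S)-2,7-bis(trimethylsilyl)hept-1-en-6-yne-3,5-diol | C=C([Si](C)(C)C)[C@@H](O)C[C@H](O)C#C[Si](C)(C)C | intermediate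
8 | (3S,5S)-2-(trimethylsilyl)hept-1-en-6-yne-3,5-diol | C=C([Si](C)(C)C)[C@@H](O)C[C@H](O)C#C | intermediate
9 | methylmagnesium bromide | C[Mg]Br | starting material
10 | carbon dioxide | O=C=O | starting material
11 | (Z)-alkenylmagnesium bromide from 8, methyl on C4, magnesium on C5 cis to C3, both hydroxyls as bromomagnesium alkoxides | C=C([Si](C)(C)C)[C@@H](O[Mg]Br)C[C@H](O[Mg]Br)/C(C)=C\[Mg]Br | intermediate
12 | (2Z,4S,6S)-4,6-dihydroxy-3-methyl-7-(trimethylsilyl)octa-2,7-dienoic acid | C=C([Si](C)(C)C)[C@@H](O)C[C@H](O)/C(C)=C\C(=O)O | intermediate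
13 | (5S)-5-[(2S)-2-hydroxy-3-(trimethylsilyl)but-3-en-1-yl]-4-methylfuran-2(5H)-one (butenolide A) | C=C([Si](C)(C)C)[C@@H](O)C[C@@H]1OC(=O)C=C1C | intermediate
14 | tert-butyl(diphenyl)(prop-2-yn-1-yloxy)silane (silyl-protected propargyl alcohol) | C#CCO[Si](c1ccccc1)(c1ccccc1)C(C)(C)C | starting material
15 | lithium acetylide of 14 | [Li]C#CCO[Si](c1ccccc1)(c1ccccc1)C(C)(C)C | intermediate
16 | dilithium dialkoxide of the ring-opened (Z)-dihydroxy enynone (open form drawn) | C=C([Si](C)(C)C)[C@@H](O[Li])C[C@H](O[Li])/C(C)=C\C(=O)C#CCO[Si](c1ccccc1)(c1ccccc1)C(C)(C)C | intermediate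
17 | (5Z,7S,9S)-1-{[tert-butyl(diphenyl)silyl]oxy}-6-methyl-7,9-bis[(triethylsilyl)oxy]-10-(trimethylsilyl)undeca-5,10-dien-2-yn-4-one | C=C([Si](C)(C)C)[C@@H](O[Si](CC)(CC)CC)C[C@H](O[Si](CC)(CC)CC)/C(C)=C\C(=O)C#CCO[Si](c1ccccc1)(c1ccccc1)C(C)(C)C | intermediate
18 | (4R,5Z,7S,9S)-1-{[tert-butyl(diphenyl)silyl]oxy}-6-methyl-7,9-bis[(triethylsilyl)oxy]-10-(trimethylsilyl)undeca-5,10-dien-2-yn-4-ol | C=C([Si](C)(C)C)[C@@H](O[Si](CC)(CC)CC)C[C@H](O[Si](CC)(CC)CC)/C(C)=C\[C@@H](O)C#CCO[Si](c1ccccc1)(c1ccccc1)C(C)(C)C | intermediate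
19 | ethenylmagnesium chloride | C=C[Mg]Cl | starting material
20 | alkenylmagnesium chloride from 18, vinyl on C7, magnesium on C11 cis to the C6 chloromagnesium alkoxide | C=C([Si](C)(C)C)[C@@H](O[Si](CC)(CC)CC)C[C@H](O[Si](CC)(CC)CC)/C(C)=C\[C@@H](O[Mg]Cl)/C(C=C)=C(/CO[Si](c1ccccc1)(c1ccccc1)C(C)(C)C)[Mg]Cl | intermediate
21 | (2Z,4R,5Z,7S,9S)-2-{[tert-butyl(diphenyl)silyl]oxymethyl}-3-ethenyl-4-hydroxy-6-methyl-7,9-bis[(triethylsilyl)oxy]-10-(trimethylsilyl)undeca-2,5,10-trienoic acid | C=C([Si](C)(C)C)[C@@H](O[Si](CC)(CC)CC)C[C@H](O[Si](CC)(CC)CC)/C(C)=C\[C@@H](O)/C(C=C)=C(/CO[Si](c1ccccc1)(c1ccccc1)C(C)(C)C)C(=O)O | intermediate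
22 | (5R)-3-{[tert-butyl(diphenyl)silyl]oxymethyl}-4-ethenyl-5-[(1Z,3S,5S)-2-methyl-3,5-bis[(triethylsilyl)oxy]-6-(trimethylsilyl)hepta-1,6-dien-1-yl]furan-2(5H)-one (butenolide B) | C=C([Si](C)(C)C)[C@@H](O[Si](CC)(CC)CC)C[C@H](O[Si](CC)(CC)CC)/C(C)=C\[C@H]1OC(=O)C(CO[Si](c2ccccc2)(c2ccccc2)C(C)(C)C)=C1C=C | intermediate
23 | (5R)-3-{[tert-butyl(diphenyl)silyl]oxymethyl}-5-[(1Z,3S,5S)-2-methyl-3,5-bis[(triethylsilyl)oxy]-6-(trimethylsilyl)hepta-1,6-dien-1-yl]-4-[2-(4,4,5,5-tetramethyl-1,3,2-dioxaborolan-2-yl)ethyl]furan-2(5H)-one | C=C([Si](C)(C)C)[C@@H](O[Si](CC)(CC)CC)C[C@H](O[Si](CC)(CC)CC)/C(C)=C\[C@H]1OC(=O)C(CO[Si](c2ccccc2)(c2ccccc2)C(C)(C)C)=C1CCB1OC(C)(C)C(C)(C)O1 | intermediate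
24 | (5R)-3-{[tert-butyl(diphenyl)silyl]oxymethyl}-5-[(1Z,3S,5S)-6-iodo-2-methyl-3,5-bis[(triethylsilyl)oxy]hepta-1,6-dien-1-yl]-4-[2-(4,4,5,5-tetramethyl-1,3,2-dioxaborolan-2-yl)ethyl]furan-2(5H)-one | C=C(I)[C@@H](O[Si](CC)(CC)CC)C[C@H](O[Si](CC)(CC)CC)/C(C)=C\[C@H]1OC(=O)C(CO[Si](c2ccccc2)(c2ccccc2)C(C)(C)C)=C1CCB1OC(C)(C)C(C)(C)O1 | intermediate
25 | alkenylmagnesium chloride from 24 (MgCl in place of iodine on C10) | C=C([Mg]Cl)[C@@H](O[Si](CC)(CC)CC)C[C@H](O[Si](CC)(CC)CC)/C(C)=C\[C@H]1OC(=O)C(CO[Si](c2ccccc2)(c2ccccc2)C(C)(C)C)=C1CCB1OC(C)(C)C(C)(C)O1 | intermediate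
26 | eleven-membered cyclic alkenyl(alkyl)pinacolatoborate with boron between C9 and C10, chloromagnesium salt | C=C1[B-]2(OC(C)(C)C(C)(C)O2)CCC3=C(CO[Si](c4ccccc4)(c4ccccc4)C(C)(C)C)C(=O)O[C@@H]3/C=C(/C)[C@@H](O[Si](CC)(CC)CC)C[C@@H]1O[Si](CC)(CC)CC.[Mg+]Cl | intermediate
27 | ten-membered carbocycle with C10 carrying iodomethyl and pinacolboryl groups (7S,9S,10Z,11aR; C10 unassigned) | ICC1(B2OC(C)(C)C(C)(C)O2)CCC3=C(CO[Si](c4ccccc4)(c4ccccc4)C(C)(C)C)C(=O)O[C@@H]3/C=C(/C)[C@@H](O[Si](CC)(CC)CC)C[C@@H]1O[Si](CC)(CC)CC | intermediate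
28 | (7S,9S,10Z,11aR)-3-{[tert-butyl(diphenyl)silyl]oxymethyl}-10-methyl-6-methylidene-7,9-bis[(triethylsilyl)oxy]-4,5,6,7,8,9-hexahydrocyclodeca[b]furan-2(11aH)-one | C=C1CCC2=C(CO[Si](c3ccccc3)(c3ccccc3)C(C)(C)C)C(=O)O[C@@H]2/C=C(/C)[C@@H](O[Si](CC)(CC)CC)C[C@@H]1O[Si](CC)(CC)CC | intermediate
29 | acetic anhydride | CC(=O)OC(C)=O | starting material
30 | (7S,9S,10Z,11aR)-3-{[tert-butyl(diphenyl)silyl]oxymethyl}-7,9-dihydroxy-10-methyl-6-methylidene-4,5,6,7,8,9-hexahydrocyclodeca[b]furan-2(11aH)-one | C=C1CCC2=C(CO[Si](c3ccccc3)(c3ccccc3)C(C)(C)C)C(=O)O[C@@H]2/C=C(/C)[C@@H](O)C[C@@H]1O | intermediate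
31 | (7S,9S,10Z,11aR)-3-{[tert-butyl(diphenyl)silyl]oxymethyl}-10-methyl-6-methylidene-2-oxo-2,4,5,6,7,8,9,11a-octahydrocyclodeca[b]furan-7,9-diyl diacetate | C=C1CCC2=C(CO[Si](c3ccccc3)(c3ccccc3)C(C)(C)C)C(=O)O[C@@H]2/C=C(/C)[C@@H](OC(C)=O)C[C@@H]1OC(C)=O | intermediate
32 | (7S,9S,10Z,11aR)-3-(hydroxymethyl)-10-methyl-6-methylidene-2-oxo-2,4,5,6,7,8,9,11a-octahydrocyclodeca[b]furan-7,9-diyl diacetate (CNP0398389.3; 1S,3S,6R in germacrane labels) | C=C1CCC2=C(CO)C(=O)O[C@@H]2/C=C(/C)[C@@H](OC(C)=O)C[C@@H]1OC(C)=O | target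

**Step count and risks**

Total step count: 13. Longest linear sequence: 13 steps (1 to 32).

Three steps most likely to fail:

Step 11 (proposed new ring-contracting closure). The alkenylmagnesium 25 may deprotonate the butenolide or eliminate the neighbouring silyloxy group before the large borate ring forms, and methoxide may epimerise C6. The fallback uses known chemistry and sets out from 22. Iododesilylation with N-iodosuccinimide gives the iodo vinyl-butenolide F1. Hydroboration of its terminal vinyl group with 9-BBN gives the B-alkyl-9-borabicyclo[3.3.1]nonane F2. B-alkyl Suzuki–Miyaura macrocyclisation (Pd(dppf)Cl2, AsPh3, Cs2CO3, DMF/THF/H2O, 0.001 M) then closes the C9–C10 bond and comes back to the route at 28.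

Step 8 (carbomagnesiation/carboxylation to butenolide B). The alkenylmagnesium 20 carries a silyloxymethyl group on the metal-bearing carbon and may eliminate to an allene at 50 °C, and heating a doubly activated carbinol is harsh. The fallback sets out from 13. Lithiated methyl propiolate is added to the lactone and the alkoxides are silylated as in step 6 to give the keto ynoate F3. Reduction with (R)-Me-CBS and catecholborane gives the hydroxy ynoate F4. Syn addition of (CH2=CH)2CuLi, trapping of the α-cuprio enoate with monomeric formaldehyde and spontaneous lactonisation give the hydroxymethyl butenolide F5. Silylation with tert-butyldiphenylsilyl chloride and imidazole comes back to the route at 22.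

Step 6 (acetylide opening of butenolide A). The acetylide may deprotonate the γ-position instead of adding, and the hydroxy enynone can close to a lactol and dehydrate to a furan. The fallback sets out from 13. MeNH(OMe)·HCl and Me3Al open the lactone to the Weinreb amide diol F6. Et3SiCl and imidazole give the bis(triethylsilyl) Weinreb amide F7. Addition of lithium acetylide 15 at −78 °C comes back to the route at 17.

**Further compounds**

F1 | step 11 | (5R)-3-{[tert-butyl(diphenyl)silyl]oxymethyl}-4-ethenyl-5-[(1Z,3S,5S)-6-iodo-2-methyl-3,5-bis[(triethylsilyl)oxy]hepta-1,6-dien-1-yl]furan-2(5H)-one | C=C(I)[C@@H](O[Si](CC)(CC)CC)C[C@H](O[Si](CC)(CC)CC)/C(C)=C\[C@H]1OC(=O)C(CO[Si](c2ccccc2)(c2ccccc2)C(C)(C)C)=C1C=C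
F2 | step 11 | (5R)-4-[2-(9-borabicyclo[3.3.1]nonan-9-yl)ethyl]-3-{[tert-butyl(diphenyl)silyl]oxymethyl}-5-[(1Z,3S,5S)-6-iodo-2-methyl-3,5-bis[(triethylsilyl)oxy]hepta-1,6-dien-1-yl]furan-2(5H)-one | C=C(I)[C@@H](O[Si](CC)(CC)CC)C[C@H](O[Si](CC)(CC)CC)/C(C)=C\[C@H]1OC(=O)C(CO[Si](c2ccccc2)(c2ccccc2)C(C)(C)C)=C1CCB1C2CCCC1CCC2
F3 | step 8 | methyl (5Z,7S,9S)-6-methyl-4-oxo-7,9-bis[(triethylsilyl)oxy]-10-(trimethylsilyl)undeca-5,10-dien-2-ynoate | C=C([Si](C)(C)C)[C@@H](O[Si](CC)(CC)CC)C[C@H](O[Si](CC)(CC)CC)/C(C)=C\C(=O)C#CC(=O)OC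
F4 | step 8 | methyl (4R,5Z,7S,9S)-4-hydroxy-6-methyl-7,9-bis[(triethylsilyl)oxy]-10-(trimethylsilyl)undeca-5,10-dien-2-ynoate | C=C([Si](C)(C)C)[C@@H](O[Si](CC)(CC)CC)C[C@H](O[Si](CC)(CC)CC)/C(C)=C\[C@@H](O)C#CC(=O)OC
F5 | step 8 | (5R)-4-ethenyl-3-(hydroxymethyl)-5-[(1Z,3S,5S)-2-methyl-3,5-bis[(triethylsilyl)oxy]-6-(trimethylsilyl)hepta-1,6-dien-1-yl]furan-2(5H)-one | C=C([Si](C)(C)C)[C@@H](O[Si](CC)(CC)CC)C[C@H](O[Si](CC)(CC)CC)/C(C)=C\[C@H]1OC(=O)C(CO)=C1C=C
F6 | step 6 | (2Z,4S,6S)-4,6-dihydroxy-N-methoxy-N,3-dimethyl-7-(trimethylsilyl)octa-2,7-dienamide | C=C([Si](C)(C)C)[C@@H](O)C[C@H](O)/C(C)=C\C(=O)N(C)OC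
F7 | step 6 | (2Z,4S,6S)-N-methoxy-N,3-dimethyl-4,6-bis[(triethylsilyl)oxy]-7-(trimethylsilyl)octa-2,7-dienamide | C=C([Si](C)(C)C)[C@@H](O[Si](CC)(CC)CC)C[C@H](O[Si](CC)(CC)CC)/C(C)=C\C(=O)N(C)OC
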